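All runs are simulated for an exercise, noise included.

The ratio of L to Q charged is 1.20 in autumn and 3.00 in spring, and E, the tris adduct, holds 3 L per Q, so L is the reagent to count.

| flask | Q | L | remark | time |
|---|---|---|---|---|
| north-west | 1 M | 0.88 M | run made earlier |  |
| south | 1 M | 1.8 M | run made earlier |  |
| west | 1 M | 2.7 M | run made earlier |  |
| autumn | 1.0 M | 1.20 M |  | 10 d |
| spring | 1.0 M | 3.00 M |  | 10 d |

| north-west: time / d | north-west: E / % | south: time / d | south: E / % | west: time / d | west: E / % |
|---|---|---|---|---|---|
| 0.417 | 0.9 | 0.417 | 6.1 | 1.04 | 31.9 |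
| 0.833 | 2.8 | 0.833 | 14.2 | 2.08 | 44.3 |
| 1.25 | 3.8 | 1.25 | 19.1 | 3.00 | 47.8 |
| 2.50 | 6.6 | 2.50 | 26.5 | 4.00 | 48.9 |
| 5.00 | 6.5 | 5.00 | 28.4 | 5.00 | 49.7 |

(scatter of a reading: 0.5 percentage points)

- which of these holds the largest part of the Q at the end of autumn (D / E / Q / Z)
- which of these holds the largest part of the Q at the end of spring (D / E / Q / Z)
- how much E is there at the end of autumn, in percent of the Q charged

*What end state do the runs show?* At the last reading, 5.00 d, E stands at 6.5% in north-west and 49.7% in west. Between them E rises by s = 0.237 L mol⁻¹ of the Q charged per M of L.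

*Is that straight line more than two points?* South was not used to draw it. With Q at 1.0 M, the line reads E = s(L − L0), where L0 = 0.606 M is the dead charge, the L charged at which the line reaches zero E. The line puts south at 28.3%, and south reads 28.4%.

*How fast is it approached?* West reaches 64.2% of its last value by 1.04 d, which gives a time constant τ of about 1.01 d. The asked 10 d is ten times that.

*Your reckoning?* For spring the line gives 56.8% of E, more than the remainder together, 43.2%, so E leads. For autumn it gives 14.1%. No run reads D or Z, so I leave those two open.

*But your readings stop at 5.00 d. Does E stay?* North-west's last two readings differ by 0.1 percentage points, less than the scatter of 0.5 points, so a slow fall could hide there. I hold 14.1% for autumn as a high estimate.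

The forecast says D for autumn, E for spring and 13.5% of E in autumn, on the view that “Plateau E is almost linear in L charged”.

Of the four asked, the flask gives Z as the largest part in autumn at 15.6%, E in spring at 57.2%, and 6.71% of E in autumn.

    Q + L → D (k = 0.00140 L mol⁻¹ min⁻¹)
    L + Z → E (k = 7.80 × 10⁻⁴ L mol⁻¹ min⁻¹)
    Q + E → J (k = 0.00240 L mol⁻¹ min⁻¹)
    Q ⇌ G (K = 5.70, k = 0.00460 min⁻¹)
    L + D → Z (k = 0.00220 L mol⁻¹ min⁻¹)

In autumn E stood at 12.4% at 5.00 d, below the line's 14.1%, with L at 5.88% of its charge. By 10.0 d L was 0.743%, E had fallen to 6.71%, and J had risen from 25.9% to 42.4%. Spring kept 22.0% of its L and held 57.2% of E, against the line's 56.8%. A further flask, like autumn but with 0.30 M of L, under L0, holds 0.144% of E at 10.0 d.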